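Retrosynthesis: the five phenols are masked as benzyl ethers. The ring D aryl–C(=O) bond is cut first (aryllithium plus the Weinreb amide of 9-phenylnonanoic acid). Next, C3–C4 and C2–O1 of the pyran ring are cut in one operation. Last, the C4–ring D bond of an ortho-hydroxybenzhydrol is cut (aryllithium plus a salicylaldehyde).
Enabling feature: pyran ring C (O1, C2, C3, C4, C4a, C8a) holds its two aryl groups cis on C2 and C4. Read backwards, this is the heterodiene O1=C8a–C4a=C4, an ortho-quinone methide of benzo ring A with ring D on C4, joined to the C3=C2 alkene of 4-vinylphenol (ring B).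
Forward order: rings A, B and D are bought as phenols. A and D are joined at C4 (step 4), ring C is the only ring built (step 6), and the 9-phenylnonanoyl chain goes onto ring D (step 10). Hydrogenolysis ends the route.
Stereochemistry: the racemic carbinol centre disappears in the planar methide. A chiral phosphoric acid chooses the face at C4, and the endo approach of ring B sets C2 cis to it. All later steps are basic, neutral or reductive, so neither benzylic centre can ionise.

Key step: step 6

Assumption: the (R)-catalyst is taken to open the methide face that leads to (2S,4S). The sense is to be checked by anomalous-dispersion X-ray analysis of the bromide made in step 8, and the equally available (S)-catalyst is used if it proves opposite.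
Remark: chroman numbering is used throughout. Hindered rotation about the C4–ring D bond gives interconverting rotamers, not further stereoisomers.

Step 1
Reactants: 1 phloroglucinol (benzene-1,3,5-triol)
Product: 2 1,3,5-tris(benzyloxy)benzene
Conditions: BnBr (3.3 equiv), K2CO3 (4 equiv), DMF, rt → 50 °C
Reagents that add atoms: benzyl bromide, BrCc1ccccc1
Why: Threefold Williamson etherification, in which a carbonate base in a dipolar aprotic solvent favours O- over C-alkylation of the phenoxide and the crystalline triether should be easy to free from C-benzylated material.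

Step 2
Reactants: 2 1,3,5-tris(benzyloxy)benzene
Product: 3 2-bromo-1,3,5-tris(benzyloxy)benzene
Conditions: NBS (1.0 equiv), CH2Cl2, −78 → 0 °C, dark
Reagents that add atoms: N-bromosuccinimide, O=C1CCC(=O)N1Br
Why: Electrophilic aromatic bromination of a ring whose three free positions are equivalent, so one equivalent of NBS at low temperature should stop at the monobromide; the bromide is needed because direct lithiation of 2 would compete with benzylic deprotonation and Wittig rearrangement.

Step 3
Reactants: 4 2,4-dihydroxybenzaldehyde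
Product: 5 4-(benzyloxy)-2-hydroxybenzaldehyde
Conditions: BnBr (1.0 equiv), NaHCO3, MeCN, 80 °C
Reagents that add atoms: benzyl bromide, BrCc1ccccc1
Why: Regioselective Williamson etherification, because the 2-hydroxyl is held in a hydrogen bond to the aldehyde and is not ionised by the weak base, so only the 4-hydroxyl is alkylated.

Step 4
Reactants: 3 2-bromo-1,3,5-tris(benzyloxy)benzene, 5 4-(benzyloxy)-2-hydroxybenzaldehyde
Product: 8 [4-(benzyloxy)-2-hydroxyphenyl][2,4,6-tris(benzyloxy)phenyl]methanol (racemic), via sodium 5-(benzyloxy)-2-formylphenolate 6 (not isolated), via [2,4,6-tris(benzyloxy)phenyl]lithium 7 (not isolated)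
Conditions: 5, NaH, THF, 0 °C; separately 3, n-BuLi, THF, −78 °C; phenolate added by cannula, −78 → 0 °C; aq NH4Cl; chromatography on Et3N-washed silica
Reagents that add atoms: none
Why: Bromine–lithium exchange outruns benzylic deprotonation at −78 °C and the aryllithium then adds 1,2 to the aldehyde of the preformed phenolate, so none of it is spent on the acidic hydroxyl; the carbinol centre forms as a racemate, which is harmless because it becomes planar in step 6.

Step 5
Reactants: 9 4-acetoxystyrene
Product: 10 4-vinylphenol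
Conditions: K2CO3 (0.2 equiv), MeOH, 0 °C → rt; pH 7 buffer; used at once
Reagents that add atoms: none
Why: Base-catalysed methanolysis (transesterification) of an aryl acetate, mild enough to leave the polymerisation-prone styrene intact when the phenol is used without storage.

Step 6
Reactants: 8 [4-(benzyloxy)-2-hydroxyphenyl][2,4,6-tris(benzyloxy)phenyl]methanol (racemic), 10 4-vinylphenol
Product: 12 (2S,4S)-7-(benzyloxy)-2-(4-hydroxyphenyl)-4-[2,4,6-tris(benzyloxy)phenyl]chroman, via (E)-ortho-quinone methide 11 (not isolated)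
Conditions: (R)-3,3'-bis(2,4,6-triisopropylphenyl)-1,1'-binaphthyl-2,2'-diyl hydrogen phosphate [(R)-TRIP] (10 mol %), 5 Å MS, toluene/CH2Cl2 (4:1), 0 °C, 10 (1.5 equiv) added slowly
Reagents that add atoms: none
Why: Proposed new method: the phosphoric acid ionises the doubly donor-stabilised carbinol of 8, water leaves, and the hydrogen-bonded (E)-ortho-quinone methide 11 (heterodiene O1=C8a–C4a=C4) takes up the alkene of 10 in an inverse-electron-demand oxa-Diels–Alder reaction in which the styrene CH2 bonds to C4 slightly ahead of O1 bonding to the para-hydroxybenzylic C2. The closest known reaction types are the chiral-phosphoric-acid-catalysed [4+2] cycloaddition of in situ ortho-quinone methides with ortho-hydroxystyrenes and the racemic phosphoric-acid-catalysed addition of plain electron-rich styrenes to such methides, both leading to cis-2,4-diarylchromans; untested is enantiocontrol when the hydroxyl sits para to the vinyl group and the methide carbon carries a 2,6-disubstituted aryl ring. Ring C closes by a concerted, asynchronous [4+2] cycloaddition, which in its stepwise limit is a 6-exo-trig capture of the para-quinone-methide-like C2 cation by the ring A phenoxide oxygen. C4 is fixed by the catalyst, whose acidic proton binds O1 of 11 while P=O can accept a hydrogen bond from the phenol of 10, so that the triisopropylphenyl walls leave one face of the planar methide open, and C2 is fixed relative to C4 by the endo approach of ring B onto the (E)-methide, which places both aryl groups cis. The step needs regio-, endo- and cross-selectivity: the first follows from the match of the nucleophilic CH2 terminus and the electrophilic C4, the second from the (E)-geometry that the bulky, twisted and symmetric ring D enforces, and the third from the far easier ionisation of 8 than protonation of 10, helped by the slow addition of 10.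

Step 7
Reactants: 12 (2S,4S)-7-(benzyloxy)-2-(4-hydroxyphenyl)-4-[2,4,6-tris(benzyloxy)phenyl]chroman
Product: 13 (2S,4S)-7-(benzyloxy)-2-[4-(benzyloxy)phenyl]-4-[2,4,6-tris(benzyloxy)phenyl]chroman
Conditions: BnBr (1.2 equiv), K2CO3, DMF, rt
Reagents that add atoms: benzyl bromide, BrCc1ccccc1
Why: Williamson etherification of the only free phenol, in which a weak base at room temperature lets alkylation cap the phenoxide before it can open ring C through a para-quinone methide, so C2 keeps its configuration.

Step 8
Reactants: 13 (2S,4S)-7-(benzyloxy)-2-[4-(benzyloxy)phenyl]-4-[2,4,6-tris(benzyloxy)phenyl]chroman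
Product: 14 (2S,4S)-7-(benzyloxy)-2-[4-(benzyloxy)phenyl]-4-[3-bromo-2,4,6-tris(benzyloxy)phenyl]chroman
Conditions: NBS (1.0 equiv), CH2Cl2, −78 → −20 °C, dark
Reagents that add atoms: N-bromosuccinimide, O=C1CCC(=O)N1Br
Why: Electrophilic aromatic bromination directed by donor count, since each free position of ring D has three oxygen donors ortho or para against two for C6 and C8 of ring A and one for ring B, and attack at either free position of ring D gives the same compound after rotation about the C4–aryl bond.

Step 9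
Reactants: 15 9-phenylnonanoic acid
Product: 17 N-methoxy-N-methyl-9-phenylnonanamide, via 9-phenylnonanoyl imidazolide 16 (not isolated)
Conditions: 1,1'-carbonyldiimidazole (1.1 equiv), CH2Cl2, rt; then MeNH(OMe)·HCl (1.2 equiv), rt
Reagents that add atoms: N,O-dimethylhydroxylamine hydrochloride, CNOC.Cl
Why: Standard Weinreb amide synthesis by acyl imidazolide activation and aminolysis, for which the unfunctionalised chain offers no competing site.

Step 10
Reactants: 14 (2S,4S)-7-(benzyloxy)-2-[4-(benzyloxy)phenyl]-4-[3-bromo-2,4,6-tris(benzyloxy)phenyl]chroman, 17 N-methoxy-N-methyl-9-phenylnonanamide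
Product: 20 1-{2,4,6-tris(benzyloxy)-3-[(2S,4S)-7-(benzyloxy)-2-[4-(benzyloxy)phenyl]chroman-4-yl]phenyl}-9-phenylnonan-1-one, via ring D aryllithium 18 (not isolated), via tetrahedral lithium adduct 19 (not isolated)
Conditions: n-BuLi (1.05 equiv), THF, −78 °C; then 17 (1.5 equiv), −78 → 0 °C; aq NH4Cl
Reagents that add atoms: none
Why: Bromine–lithium exchange at −78 °C is faster than deprotonation of the benzyl ethers or of C2–H and C4–H, and the Weinreb ketone synthesis halts at the chelated adduct 19 until work-up, so the ketone is installed without any acid reaching the two benzylic stereocentres.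

Step 11
Reactants: 20 1-{2,4,6-tris(benzyloxy)-3-[(2S,4S)-7-(benzyloxy)-2-[4-(benzyloxy)phenyl]chroman-4-yl]phenyl}-9-phenylnonan-1-one
Product: 21 1-{2,4,6-trihydroxy-3-[(2S,4S)-7-hydroxy-2-(4-hydroxyphenyl)chroman-4-yl]phenyl}-9-phenylnonan-1-one (CNP0175574.4)
Conditions: H2 (1 atm), Pd(OH)2/C, THF/MeOH (1:1), rt, stopped after uptake of five equivalents
Reagents that add atoms: none
Why: Catalytic hydrogenolysis of five aryl benzyl ethers, a reaction class in which the cyclic C2–O1 bond of flavans and the hindered, doubly ortho-oxygenated aryl ketone of acylphloroglucinols react much more slowly than O-benzyl groups, so both stereocentres should pass unchanged.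

Compound list
1 | phloroglucinol | Oc1cc(O)cc(O)c1 | starting material
2 | 1,3,5-tris(benzyloxy)benzene | c1ccccc1COc1cc(OCc2ccccc2)cc(OCc2ccccc2)c1 | intermediate
3 | 2-bromo-1,3,5-tris(benzyloxy)benzene | Brc1c(OCc2ccccc2)cc(OCc2ccccc2)cc1OCc1ccccc1 | intermediate
4 | 2,4-dihydroxybenzaldehyde | O=Cc1ccc(O)cc1O | starting material
5 | 4-(benzyloxy)-2-hydroxybenzaldehyde | O=Cc1ccc(OCc2ccccc2)cc1O | intermediate
6 | sodium 5-(benzyloxy)-2-formylphenolate | [Na+].[O-]c1cc(OCc2ccccc2)ccc1C=O | intermediate
7 | [2,4,6-tris(benzyloxy)phenyl]lithium | [Li]c1c(OCc2ccccc2)cc(OCc2ccccc2)cc1OCc1ccccc1 | intermediate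
8 | [4-(benzyloxy)-2-hydroxyphenyl][2,4,6-tris(benzyloxy)phenyl]methanol, racemic | OC(c1ccc(OCc2ccccc2)cc1O)c1c(OCc2ccccc2)cc(OCc2ccccc2)cc1OCc1ccccc1 | intermediate
9 | 4-acetoxystyrene | CC(=O)Oc1ccc(C=C)cc1 | starting material
10 | 4-vinylphenol | C=Cc1ccc(O)cc1 | intermediate
11 | (6E)-3-(benzyloxy)-6-{[2,4,6-tris(benzyloxy)phenyl]methylidene}cyclohexa-2,4-dien-1-one | O=C1C=C(OCc2ccccc2)C=C/C1=C\c1c(OCc2ccccc2)cc(OCc2ccccc2)cc1OCc1ccccc1 | intermediate
12 | (2S,4S)-7-(benzyloxy)-2-(4-hydroxyphenyl)-4-[2,4,6-tris(benzyloxy)phenyl]chroman | c1ccccc1COc1cc(OCc2ccccc2)c(c(OCc2ccccc2)c1)[C@H]1C[C@@H](c2ccc(O)cc2)Oc2cc(OCc3ccccc3)ccc21 | intermediate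
13 | (2S,4S)-7-(benzyloxy)-2-[4-(benzyloxy)phenyl]-4-[2,4,6-tris(benzyloxy)phenyl]chroman | c1ccccc1COc1cc(OCc2ccccc2)c(c(OCc2ccccc2)c1)[C@H]1C[C@@H](c2ccc(OCc3ccccc3)cc2)Oc2cc(OCc3ccccc3)ccc21 | intermediate
14 | (2S,4S)-7-(benzyloxy)-2-[4-(benzyloxy)phenyl]-4-[3-bromo-2,4,6-tris(benzyloxy)phenyl]chroman | Brc1c(OCc2ccccc2)cc(OCc2ccccc2)c([C@H]2C[C@@H](c3ccc(OCc4ccccc4)cc3)Oc3cc(OCc4ccccc4)ccc32)c1OCc1ccccc1 | intermediate
15 | 9-phenylnonanoic acid | OC(=O)CCCCCCCCc1ccccc1 | starting material
16 | 1-(1H-imidazol-1-yl)-9-phenylnonan-1-one | O=C(CCCCCCCCc1ccccc1)n1ccnc1 | intermediate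
17 | N-methoxy-N-methyl-9-phenylnonanamide | CON(C)C(=O)CCCCCCCCc1ccccc1 | intermediate
18 | {2,4,6-tris(benzyloxy)-3-[(2S,4S)-7-(benzyloxy)-2-[4-(benzyloxy)phenyl]chroman-4-yl]phenyl}lithium | [Li]c1c(OCc2ccccc2)cc(OCc2ccccc2)c([C@H]2C[C@@H](c3ccc(OCc4ccccc4)cc3)Oc3cc(OCc4ccccc4)ccc32)c1OCc1ccccc1 | intermediate
19 | lithium alkoxide of the hemiaminal from 18 and 17 (new carbon centre undefined, lost on work-up) | [Li]OC(CCCCCCCCc1ccccc1)(N(C)OC)c1c(OCc2ccccc2)cc(OCc2ccccc2)c([C@H]2C[C@@H](c3ccc(OCc4ccccc4)cc3)Oc3cc(OCc4ccccc4)ccc32)c1OCc1ccccc1 | intermediate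
20 | 1-{2,4,6-tris(benzyloxy)-3-[(2S,4S)-7-(benzyloxy)-2-[4-(benzyloxy)phenyl]chroman-4-yl]phenyl}-9-phenylnonan-1-one | O=C(CCCCCCCCc1ccccc1)c1c(OCc2ccccc2)cc(OCc2ccccc2)c([C@H]2C[C@@H](c3ccc(OCc4ccccc4)cc3)Oc3cc(OCc4ccccc4)ccc32)c1OCc1ccccc1 | intermediate
21 | 1-{2,4,6-trihydroxy-3-[(2S,4S)-7-hydroxy-2-(4-hydroxyphenyl)chroman-4-yl]phenyl}-9-phenylnonan-1-one | O=C(CCCCCCCCc1ccccc1)c1c(O)cc(O)c([C@H]2C[C@@H](c3ccc(O)cc3)Oc3cc(O)ccc32)c1O | target

Total step count: 11. Longest linear sequence: 8 steps (1, 2, 4, 6, 7, 8, 10, 11).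

Steps most likely to fail

First, step 6.
- **What may go wrong:** facial selectivity may be poor, because the hydroxyl of 10 lies far from the reacting alkene and may not reach the phosphate that holds the methide. Acid-induced oligomerisation of 10 and slow capture of a strongly stabilised methide are further dangers.
- **Fallback:** it uses known chemistry only, sets out from 5 and 8 and rejoins the route at 13. The alkene is given an ortho-hydroxyl as a traceless handle, which brings the cycloaddition into the substrate class for which the asymmetric reaction is established.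
- **Sequence:** Wittig methylenation of 5 (Ph3PCH3Br and KOt-Bu, 2.2 equiv each, THF, 0 °C) should give 5-(benzyloxy)-2-vinylphenol F1. Under the chiral phosphoric acid, F1 and 8 should give, by way of 11, (2S,4S)-7-(benzyloxy)-2-[4-(benzyloxy)-2-hydroxyphenyl]-4-[2,4,6-tris(benzyloxy)phenyl]chroman F2. Its only free phenol is converted (Tf2O, pyridine, CH2Cl2, 0 °C) into 5-(benzyloxy)-2-{(2S,4S)-7-(benzyloxy)-4-[2,4,6-tris(benzyloxy)phenyl]chroman-2-yl}phenyl trifluoromethanesulfonate F3. Palladium-catalysed formate reduction of the aryl triflate (Pd(OAc)2, PPh3, HCO2H, Et3N, DMF, 60 °C) leaves benzyl ethers alone and delivers 13. Steps 5 and 7 then fall away.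

Second, step 8.
- **What may go wrong:** bromination may spread to C6 or C8 of ring A, which carries two oxygen donors, or run on to double bromination of ring D.
- **Fallback:** it sets out from 2 and rejoins the route at 14. The bromine is placed before ring D is attached and is carried through the cycloaddition as a spectator.
- **Sequence:** two equivalents of NBS convert 2 into 2,4-dibromo-1,3,5-tris(benzyloxy)benzene F4. One equivalent of n-BuLi (THF, −78 °C) exchanges a single bromine to give [3-bromo-2,4,6-tris(benzyloxy)phenyl]lithium F5. Addition of F5 to phenolate 6 gives racemic [4-(benzyloxy)-2-hydroxyphenyl][3-bromo-2,4,6-tris(benzyloxy)phenyl]methanol F6. Under the conditions of step 6 this passes through (6E)-3-(benzyloxy)-6-{[3-bromo-2,4,6-tris(benzyloxy)phenyl]methylidene}cyclohexa-2,4-dien-1-one F7 and adds 10 to give (2S,4S)-7-(benzyloxy)-4-[3-bromo-2,4,6-tris(benzyloxy)phenyl]-2-(4-hydroxyphenyl)chroman F8. Benzylation as in step 7 gives 14.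

Third, step 10.
- **What may go wrong:** the aryllithium sits between two benzyloxy groups and may add slowly. It could then be quenched by proton transfer from the alpha-CH2 of the amide or from a benzylic OCH2, followed by Wittig rearrangement.
- **Fallback:** it sets out from 12 and rejoins the route at 21. The polarity is reversed, so that ring D acts as the nucleophile in an electrophilic acylation.
- **Sequence:** hydrogenolysis of the four benzyl ethers of 12 (H2, Pd(OH)2/C, THF/MeOH) gives 2-[(2S,4S)-7-hydroxy-2-(4-hydroxyphenyl)chroman-4-yl]benzene-1,3,5-triol F9. Friedel–Crafts C-acylation with acid 15 in BF3·OEt2 at the lowest workable temperature should strike the phloroglucinol ring, which is the most nucleophilic ring and has two equivalent free positions.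
- **Why it is held in reserve:** this path is shorter, but it exposes both benzylic centres to a strong Lewis acid.

Further compounds
F1 | step 6 | 5-(benzyloxy)-2-vinylphenol | C=Cc1ccc(OCc2ccccc2)cc1O
F2 | step 6 | (2S,4S)-7-(benzyloxy)-2-[4-(benzyloxy)-2-hydroxyphenyl]-4-[2,4,6-tris(benzyloxy)phenyl]chroman | c1ccccc1COc1cc(OCc2ccccc2)c(c(OCc2ccccc2)c1)[C@H]1C[C@@H](c2ccc(OCc3ccccc3)cc2O)Oc2cc(OCc3ccccc3)ccc21
F3 | step 6 | 5-(benzyloxy)-2-{(2S,4S)-7-(benzyloxy)-4-[2,4,6-tris(benzyloxy)phenyl]chroman-2-yl}phenyl trifluoromethanesulfonate | c1ccccc1COc1cc(OCc2ccccc2)c(c(OCc2ccccc2)c1)[C@H]1C[C@@H](c2ccc(OCc3ccccc3)cc2OS(=O)(=O)C(F)(F)F)Oc2cc(OCc3ccccc3)ccc21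
F4 | step 8 | 2,4-dibromo-1,3,5-tris(benzyloxy)benzene | Brc1c(OCc2ccccc2)cc(OCc2ccccc2)c(Br)c1OCc1ccccc1
F5 | step 8 | [3-bromo-2,4,6-tris(benzyloxy)phenyl]lithium | [Li]c1c(OCc2ccccc2)cc(OCc2ccccc2)c(Br)c1OCc1ccccc1
F6 | step 8 | [4-(benzyloxy)-2-hydroxyphenyl][3-bromo-2,4,6-tris(benzyloxy)phenyl]methanol, racemic | OC(c1ccc(OCc2ccccc2)cc1O)c1c(OCc2ccccc2)cc(OCc2ccccc2)c(Br)c1OCc1ccccc1
F7 | step 8 | (6E)-3-(benzyloxy)-6-{[3-bromo-2,4,6-tris(benzyloxy)phenyl]methylidene}cyclohexa-2,4-dien-1-one | O=C1C=C(OCc2ccccc2)C=C/C1=C\c1c(OCc2ccccc2)cc(OCc2ccccc2)c(Br)c1OCc1ccccc1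
F8 | step 8 | (2S,4S)-7-(benzyloxy)-4-[3-bromo-2,4,6-tris(benzyloxy)phenyl]-2-(4-hydroxyphenyl)chroman | Brc1c(OCc2ccccc2)cc(OCc2ccccc2)c([C@H]2C[C@@H](c3ccc(O)cc3)Oc3cc(OCc4ccccc4)ccc32)c1OCc1ccccc1
F9 | step 10 | 2-[(2S,4S)-7-hydroxy-2-(4-hydroxyphenyl)chroman-4-yl]benzene-1,3,5-triol | Oc1cc(O)c(c(O)c1)[C@H]1C[C@@H](c2ccc(O)cc2)Oc2cc(O)ccc21
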